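The earlier runs and the new flask come from a simulation from invented constants.

If I run this flask as a slowed film, the earlier runs give me frames to read it by, though none has its charges.

| flask | substrate | coupling partner | remark | time |
|---|---|---|---|---|
| midnight | 0.55 M | 0.80 equiv (fed, over 40 min) | run made earlier; the fed solution adds 0.10 times the starting volume |  |
| spring | 0.83 M | 0.80 equiv (fed, over 40 min) | run made earlier; the fed solution adds 0.10 times the starting volume |  |
| summer | 1.1 M | 1.6 equiv (fed, over 40 min) | run made earlier; the fed solution adds 0.10 times the starting volume |  |
| flask | 1.1 M | 0.800 equiv (fed, over 40 min) | the fed solution adds 0.10 times the starting volume | 4.0 h |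

- midnight (time / h: isomer of the product / %, target / %, substrate / %): 0.250: 11, 6, 84; 0.833: 57, 3, 40; 1.33: 69, 0, 30; 2.50: 77, 0, 23; 3.00: 77, 0, 19
- spring (time / h: isomer of the product / %, target / %, substrate / %): 0.667: 52, 7, 41; 1.33: 73, 0, 23; 2.00: 78, 0, 25; 2.50: 81, 0, 22; 3.00: 79, 0, 21
- summer (time / h: isomer of the product / %, target / %, substrate / %): 0.250: 31, 11, 60; 0.833: 93, 2, 1; 1.33: 100, 0, 2; 2.50: 98, 0, 0; 3.00: 98, 0, 0

(readings scatter by 1.5 percentage points)

- charges are per starting volume, the dose included; the dosed solution carries all of it

- where most of what was charged as substrate, at 4.0 h is found (target / isomer of the product / substrate)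
- the largest share itself, whichever of these holds it, in percent of the substrate charged

In the first instants the coupling partner trickles into the substrate, and target and isomer of the product appear side by side: the summer run reads 11% target and 31% isomer at 0.250 h. In the middle, at the end of the feed, the spring run, which has the equivalents of this flask, reads 52% isomer and 7% target at 0.667 h, together 59.0%. Target then reads 0% at 1.33 h while isomer climbs to 73%, so target is a passing stock.

For the end I count. With 0.80 equiv of partner the spring run reads 81% isomer at 2.50 h, and with 1.6 equiv the summer run, which also starts with more substrate, reads 100% at 1.33 h, so I take it that each substrate that leaves takes one coupling partner with it. If I divide the rate at which substrate goes by the rate at which partner goes, I get one at each moment and time drops out. In this flask the partner is the limiting reagent, so the flask's ceiling is 80.0%: the equivalents of partner read as a share of the substrate charged, the partner ceiling. The spring run, at a lower substrate concentration, reads 81% by 2.50 h, and the flask gets 4.0 h. So my reckoning for the flask is isomer at the ceiling, with 20.0% substrate remaining.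

The forecast gives isomer of the product at 80%, on the grounds that “the plateau barely depends on concentration, though the dilute run is slower”.

The flask gives isomer of the product at 80.0%, which stands on the ceiling, with 20.0% substrate and 0% target.

    substrate + coupling partner → isomer of the product (k = 0.00330 M⁻¹ s⁻¹)
    substrate + coupling partner ⇌ target (K = 0.760 M⁻¹, k = 0.00490 M⁻¹ s⁻¹)

At 0.506 h the half-life of substrate in the flask by the path to isomer is 0.39 h, shorter than the time allowed. At 4.00 h, with the coupling partner at 0.0170% of its charge, that half-life in the flask is 18 d, far longer than the time allowed. A second flask, like this one but charged with 0.320 equiv of partner, has a ceiling of 32.0% and ends at 32.0% isomer.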